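If a flask of starting material and partner sits at a level for days, I want a number in which time has dropped out, because it can be carried to the next change.

| flask | starting material | partner | second substrate | temperature | remark | time |
|---|---|---|---|---|---|---|
| epsilon | 0.80 M | 0.96 M | 0.40 M | 25 °C | the very flask that is asked about, followed so far |  |
| zeta | 0.80 M | 0.96 M | 0.40 M | 10 °C | run made earlier |  |
| flask | 0.80 M | 0.960 M | 0.400 M | 25 °C |  | 8.0 d |

| run | time / h | target / % | starting material / % |
|---|---|---|---|
| epsilon | 10.0 | 26.9 | 26.2 |
| epsilon | 20.0 | 27.7 | 28.6 |
| epsilon | 30.0 | 25.5 | 30.8 |
| epsilon | 60.0 | 26.9 | 33.5 |
| epsilon | 120 | 25.1 | 33.7 |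
| zeta | 20.0 | 25.9 | 17.2 |
| zeta | 40.0 | 17.4 | 16.8 |
| zeta | 60.0 | 17.1 | 18.0 |
| zeta | 120 | 16.0 | 20.7 |
| zeta | 240 | 15.6 | 24.2 |

(each reading ± 1 percentage point)
- removed target is counted in
- on the list of suspects stand: target -> over-reaction product; second substrate + partner -> second product; target <-> isomer of the product; starting material + partner <-> target
- noon: change nothing and wait 15 d more
- midnight: at 8.0 d raise the temperature by 10 K, then wait 15 d
- summer: at 8.0 d take out 90 % of the target then present, then wait 15 d
- target, in percent of the starting material first charged, at 8.0 d
- what to do for the largest gain in target; "none" if nothing gains more than 2 percentage points (noon / midnight / summer / none)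
- target present, with what was taken out counted in, in percent of the starting material first charged, after midnight
- target present, with what was taken out counted in, in percent of the starting material first charged, after summer

In epsilon the curve began steeply: by 10.0 h starting material stood at 26.2 %, a mean loss of 0.0738 /h of the charge, and target already stood at 26.9 %, so the knee lay before the first reading. Starting material then climbed back, crossed target near 14.4 h as far as the scatter lets one read, and reached 33.7 %. Target ran level, its last three readings averaging 25.8 %, and that was my figure for 8.0 d.

The step from 33.5 % to 33.7 % was within the scatter, so I assumed that second substrate had by then taken its whole 0.40 M of partner. That left free partner at 0.0296 M, a rough figure, since one point of scatter moves it by 0.00800 M. Bound starting material, which I took to be target and isomer together, divided by free starting material times free partner, is forward rate over back rate at rest, an apparent equilibrium constant; I call it the holding number 66.5 /M. The isomer-to-target ratio read 1.64.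

Taking out target removes equal amounts of starting material and partner from the balance, so free starting material minus free partner stays at 0.240 M. Removing 23.3 % of the charge leaves 0.614 M in play, and the holding number then gives free starting material 0.260 M. Target with the removed part counted in comes to 40.0 %. That stood above my level for target, so I chose summer. In zeta starting material was still rising, from 20.7 % to 24.2 %, so that run gave me no level and I set no number on midnight.

The forecast gave 25.6 %, summer, 31 % and 40 %, saying “Removing target re-equilibrates the remaining pool”.

The flask gave 23.8 %, with summer best at 13 percentage points against −1.4 points for noon and −2.9 points for midnight, and 20.9 % and 36.7 %.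

    target → over-reaction product (k = 8.20 × 10⁻⁶ /min, Ea = 115 kJ/mol)
    second substrate + partner → second product (k = 0.0310 /M/min, Ea = 71.0 kJ/mol)
    target ⇌ isomer of the product (K = 1.70, k = 0.0130 /min, Ea = 97.0 kJ/mol, ΔH = −39.0 kJ/mol)
    starting material + partner ⇌ target (K = 26.0 /M, k = 0.0400 /M/min, Ea = 52.0 kJ/mol, ΔH = −49.0 kJ/mol)
    (constants at 25 °C)

The flask had not come to rest. At 192 h its simulated amounts give a holding number of 70.2 /M, and at ten times the time, 1920 h, they give 70.2 /M. Starting material stood at 33.4 % and then 32.6 %, yet over-reaction product grew from 2.33 % to 19.8 % and target sank to 17.6 %.

In the neighbour flask with 0.48 M of starting material, free starting material minus free partner becomes −0.0800 M, and the holding number gives free starting material 10.4 % of its charge and target 33.9 %. That neighbour gave 9.78 % and 32.3 %.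

(The runs are calculated from invented constants; noise was put on by code.)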